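**Plan**
- Target numbering is used throughout: ring B is C1 (ketone), C2, C3 (carbinol), C4 (methine), C4a, C8a; pyranone atoms are primed.
- Retrosynthetic cuts, in order: pyranone O1'–C2' and C5'–C6' (back to a C4 carbaldehyde and a dioxinone); C1=O back to a C1=C2 alkene; then C3–C4, which returns ring B to an isochroman-3-one (C1–O re-formed, C6' as lactone carbonyl); last the lactone C–O bond, the C1–C2 aldol bond and the aryl–C4 bond.
- Enabling feature: in ring B the carboxyl-level carbon C6' sits on C4 next to the oxygenated quaternary C3, and C1/C2 can be an alkene. This γ,δ-unsaturated β-silyloxy acid is what an Ireland–Claisen shift of an isochroman-3-one with a ketone enol ether on C1 delivers.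
- Forward: the side chains are joined to the purchased arene (steps 1–5), the lactone ring closes (step 6) and is converted into carbocyclic ring B (step 7), C1 is oxidised (steps 9–10), and the pyranone ring closes last (step 14).
- Stereochemistry: one catalytic enantioselective Mukaiyama aldol sets the C1 carbinol; the boat [3,3] transition state relays it to C4 and, through the (Z)-enol ether, to C3; C1 then becomes the ketone.

Key step: step 7

Assumption: the (S,S) antipode of the bisphosphoramide catalyst in step 5 is taken to direct the enol silane to the Si face of aldehyde 7; if the sense is the opposite one, the (R,R) antipode is used and nothing else changes.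

Step 1
Reactants: 1 2-bromo-6-hydroxybenzaldehyde
Product: 2 2-(benzyloxy)-6-bromobenzaldehyde
Conditions: BnBr, K2CO3, DMF, rt
Reagents that add atoms: benzyl bromide, BrCc1ccccc1
Why: Williamson O-alkylation of the phenoxide is expected to proceed cleanly, the aldehyde and aryl bromide being inert to carbonate base.

Step 2
Reactants: 2 2-(benzyloxy)-6-bromobenzaldehyde
Product: 3 2-[2-(benzyloxy)-6-bromophenyl]-1,3-dioxolane
Conditions: ethylene glycol, TsOH·H2O (cat.), PhMe, reflux (Dean–Stark)
Reagents that add atoms: ethylene glycol, OCCO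
Why: Acid-catalysed acetalisation with azeotropic removal of water masks the aldehyde, which would otherwise undergo Reformatsky addition in step 3.

Step 3
Reactants: 3 2-[2-(benzyloxy)-6-bromophenyl]-1,3-dioxolane; 4 tert-butyl bromoacetate
Product: 6 tert-butyl 2-[3-(benzyloxy)-2-(1,3-dioxolan-2-yl)phenyl]acetate, via zinc enolate 5 (not isolated)
Conditions: Zn dust, TMSCl (cat.), THF, rt; then 3, Pd2(dba)3 (2 mol %), XPhos (8 mol %), THF, 60 °C
Reagents that add atoms: none
Why: Zinc insertion into the C–Br bond of 4 gives the Reformatsky reagent, which undergoes Negishi coupling with the aryl bromide under zerovalent palladium and a bulky biaryl phosphine that tolerates the ortho substituent, while acetal, ester and benzyl ether are inert to the mild zinc enolate.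

Step 4
Reactants: 6 tert-butyl 2-[3-(benzyloxy)-2-(1,3-dioxolan-2-yl)phenyl]acetate
Product: 7 tert-butyl 2-[3-(benzyloxy)-2-formylphenyl]acetate
Conditions: 1 M aq. HCl, THF, rt
Reagents that add atoms: water, O
Why: Aryl dioxolanes hydrolyse in dilute aqueous acid at room temperature, conditions under which the tert-butyl ester and the benzyl ether should persist.

Step 5
Reactants: 7 tert-butyl 2-[3-(benzyloxy)-2-formylphenyl]acetate; 8 trimethyl[(1-phenylethenyl)oxy]silane
Product: 9 tert-butyl 2-{3-(benzyloxy)-2-[(1S)-1-hydroxy-3-oxo-3-phenylpropyl]phenyl}acetate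
Conditions: SiCl4, (S,S)-bisphosphoramide catalyst (1,1'-binaphthyl-2,2'-diamine-derived, pentane-1,5-diyl linker; 5 mol %), i-Pr2NEt (cat.), CH2Cl2, −78 °C; aq. NaHCO3
Reagents that add atoms: none
Why: In this Lewis-base-catalysed, SiCl4-mediated enantioselective Mukaiyama aldol addition the chiral phosphoramide-bound silyl cation activates the aromatic aldehyde and shields one face, so that the enol silane of acetophenone should add to the Si face and set the (S)-carbinol, the ester and ether being untouched at −78 °C.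

Step 6
Reactants: 9 tert-butyl 2-{3-(benzyloxy)-2-[(1S)-1-hydroxy-3-oxo-3-phenylpropyl]phenyl}acetate
Product: 10 (1S)-8-(benzyloxy)-1-(2-oxo-2-phenylethyl)isochroman-3-one
Conditions: TFA, CH2Cl2 (1:4), 0 °C → rt
Reagents that add atoms: none
Why: Acidolysis of the tert-butyl ester and 6-exo-trig lactonisation by acyl substitution leave the carbinol C–O bond intact, so the configuration is retained, and the low temperature and short time are chosen to avoid benzylic ionisation or dehydration of the aldol.

Step 7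
Reactants: 10 (1S)-8-(benzyloxy)-1-(2-oxo-2-phenylethyl)isochroman-3-one
Product: 13 (1S,2S)-5-(benzyloxy)-2-phenyl-2-(triethylsilyloxy)-1,2-dihydronaphthalene-1-carboxylic acid, via bis-silyl isochromene 11 (not isolated), via triethylsilyl ester 12 (not isolated)
Conditions: TESOTf (3.5 equiv), Et3N (5 equiv), PhMe, −78 °C → rt, then 60 °C; 10% aq. citric acid, THF, 0 °C
Reagents that add atoms: triethylsilyl trifluoromethanesulfonate, CC[Si](CC)(CC)OS(=O)(=O)C(F)(F)F
Why: Soft enolisation with TESOTf/Et3N should first convert the phenyl ketone into its (Z)-silyl enol ether and then the lactone into its silyl ketene acetal 11, whose ketene-acetal and allylic enol-ether units form the 1,5-diene of an Ireland–Claisen [3,3] shift, the closest known cases being the rearrangements of six-membered lactone ketene acetals that carry an alkenyl group on the carbinol carbon. Ring B closes by suprafacial bond formation between the ketene-acetal carbon (C4) and the enol-ether carbon (C3) while the lactone C1–O bond breaks, a formal 6-endo closure onto the enol ether that the benzo tether restricts to a boat, bicyclo[2.2.2]-like transition state. C4 is controlled by the C1 carbinol centre, because the enol ether can reach the ketene acetal only across the ring face that carries it, and C3 is controlled by the (Z)-geometry, which in the boat places phenyl cis and the silyloxy group trans to the carboxyl. The selectivities needed are (Z)-enolisation, secured by allylic strain between phenyl and the β-substituent in aryl ketone enol ethers, and silylation that outruns β-elimination of the acyloxy group, secured by the absence of a free enolate and by the non-polar solvent. The peri benzyloxy group should push the C1 side chain into the pseudo-axial position that the shift requires, and the donor oxygen on the migrating terminus together with the benzylic ketene acetal should let it proceed near room temperature. Mild aqueous acid then hydrolyses silyl ester 12 to acid 13 and should leave the hindered tertiary silyl ether intact.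

Step 8
Reactants: 13 (1S,2S)-5-(benzyloxy)-2-phenyl-2-(triethylsilyloxy)-1,2-dihydronaphthalene-1-carboxylic acid
Product: 14 [(1R,2S)-5-(benzyloxy)-2-phenyl-2-(triethylsilyloxy)-1,2-dihydronaphthalen-1-yl]methanol
Conditions: LiAlH4, THF, 0 °C → rt
Reagents that add atoms: none
Why: Hydride reduction of the carboxylate gives the primary alcohol without touching the styrenic alkene or the ethers, the carboxylate resists α-deprotonation so C4 is safe, and the trans-diaxial relation of the new alkoxide and the silyloxy group should disfavour O-to-O silyl transfer (the descriptor at the methine carbon changes only because the priorities change).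

Step 9
Reactants: 14 [(1R,2S)-5-(benzyloxy)-2-phenyl-2-(triethylsilyloxy)-1,2-dihydronaphthalen-1-yl]methanol
Product: 15 (3S,4R)-8-(benzyloxy)-4-(hydroxymethyl)-3-phenyl-3-(triethylsilyloxy)-1,2,3,4-tetrahydronaphthalen-1-ol (both C1 epimers)
Conditions: Co(acac)2 (20 mol %), PhSiH3, O2 (1 atm), THF, rt
Reagents that add atoms: dioxygen, O=O
Why: In this Mukaiyama hydration a cobalt hydride transfers a hydrogen atom to C2 to give the benzylic C1 radical, which is trapped by dioxygen and reduced to the alcohol with Markovnikov regiochemistry; the configuration of the new carbinol is irrelevant because it is oxidised in step 10, and any C1 ketone formed directly is carried along.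

Step 10
Reactants: 15 (3S,4R)-8-(benzyloxy)-4-(hydroxymethyl)-3-phenyl-3-(triethylsilyloxy)-1,2,3,4-tetrahydronaphthalen-1-ol
Product: 16 (1S,2S)-5-(benzyloxy)-4-oxo-2-phenyl-2-(triethylsilyloxy)-1,2,3,4-tetrahydronaphthalene-1-carbaldehyde
Conditions: Dess–Martin periodinane (3 equiv), NaHCO3, CH2Cl2, 0 °C → rt
Reagents that add atoms: none
Why: Buffered Dess–Martin oxidation should convert the benzylic secondary and the primary alcohol into ketone and aldehyde in one flask under non-basic conditions that spare the enolisable α-aryl aldehyde centre, and the crude aldehyde is used at once.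

Step 11
Reactants: 17 2,2,6-trimethyl-4H-1,3-dioxin-4-one
Product: 18 [(2,2-dimethyl-6-methylidene-6H-1,3-dioxin-4-yl)oxy]trimethylsilane
Conditions: LiN(i-Pr)2 (LDA), THF, −78 °C; TMSCl
Reagents that add atoms: chlorotrimethylsilane, C[Si](C)(C)Cl
Why: Kinetic γ-deprotonation of the dioxinone and O-silylation of the dienolate is the standard preparation of this vinylogous nucleophile.

Step 12
Reactants: 16 (1S,2S)-5-(benzyloxy)-4-oxo-2-phenyl-2-(triethylsilyloxy)-1,2,3,4-tetrahydronaphthalene-1-carbaldehyde; 18 [(2,2-dimethyl-6-methylidene-6H-1,3-dioxin-4-yl)oxy]trimethylsilane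
Product: 19 6-{2-[(1R,2S)-5-(benzyloxy)-4-oxo-2-phenyl-2-(triethylsilyloxy)-1,2,3,4-tetrahydronaphthalen-1-yl]-2-hydroxyethyl}-2,2-dimethyl-4H-1,3-dioxin-4-one (both carbinol epimers)
Conditions: BF3·OEt2, CH2Cl2, −78 °C; aq. NaHCO3
Reagents that add atoms: none
Why: In this vinylogous Mukaiyama aldol addition the silyl dienol ether should attack through its γ-carbon the BF3-activated aldehyde in preference to the less electrophilic aryl ketone, the Lewis acidic low-temperature conditions avoid enolisation at C4, and the new carbinol is oxidised in step 13.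

Step 13
Reactants: 19 6-{2-[(1R,2S)-5-(benzyloxy)-4-oxo-2-phenyl-2-(triethylsilyloxy)-1,2,3,4-tetrahydronaphthalen-1-yl]-2-hydroxyethyl}-2,2-dimethyl-4H-1,3-dioxin-4-one
Product: 20 6-{2-[(1S,2S)-5-(benzyloxy)-4-oxo-2-phenyl-2-(triethylsilyloxy)-1,2,3,4-tetrahydronaphthalen-1-yl]-2-oxoethyl}-2,2-dimethyl-4H-1,3-dioxin-4-one
Conditions: Dess–Martin periodinane, NaHCO3, CH2Cl2, rt
Reagents that add atoms: none
Why: Dess–Martin oxidation of δ-hydroxy dioxinones to the β-keto dioxinones is routine, and enolisation of the product should run toward the doubly activated methylene and not toward C4.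

Step 14
Reactants: 20 6-{2-[(1S,2S)-5-(benzyloxy)-4-oxo-2-phenyl-2-(triethylsilyloxy)-1,2,3,4-tetrahydronaphthalen-1-yl]-2-oxoethyl}-2,2-dimethyl-4H-1,3-dioxin-4-one
Product: 22 (3S,4R)-8-(benzyloxy)-4-(4-hydroxy-2-oxo-2H-pyran-6-yl)-3-phenyl-3-(triethylsilyloxy)-3,4-dihydronaphthalen-1(2H)-one, via acylketene 21 (not isolated)
Conditions: PhMe, 110 °C
Reagents that add atoms: none
Why: Thermal retro-[4+2] loss of acetone from the dioxinone gives the acylketene, which is captured by the enol oxygen of the side-chain ketone in a 6π oxa-electrocyclisation and tautomerises to the 4-hydroxy-2-pyranone under neutral conditions; no free hydroxyl competes, and the R descriptor at C4 reflects only the priority of the silyl ether, not a change in space.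

Step 15
Reactants: 22 (3S,4R)-8-(benzyloxy)-4-(4-hydroxy-2-oxo-2H-pyran-6-yl)-3-phenyl-3-(triethylsilyloxy)-3,4-dihydronaphthalen-1(2H)-one
Product: 23 (3S,4S)-8-(benzyloxy)-3-hydroxy-4-(4-hydroxy-2-oxo-2H-pyran-6-yl)-3-phenyl-3,4-dihydronaphthalen-1(2H)-one
Conditions: HF·pyridine, pyridine, THF, 0 °C → rt
Reagents that add atoms: none
Why: Buffered fluoride desilylation should cleave the tertiary triethylsilyl ether without a basic step, so that retro-aldol cleavage or β-elimination of the β-hydroxy ketone is avoided.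

Step 16
Reactants: 23 (3S,4S)-8-(benzyloxy)-3-hydroxy-4-(4-hydroxy-2-oxo-2H-pyran-6-yl)-3-phenyl-3,4-dihydronaphthalen-1(2H)-one
Product: 24 (3S,4S)-3,8-dihydroxy-4-(4-hydroxy-2-oxo-2H-pyran-6-yl)-3-phenyl-3,4-dihydronaphthalen-1(2H)-one
Conditions: H2 (1 atm), Pd/C, EtOAc, rt
Reagents that add atoms: none
Why: Hydrogenolysis of the benzyl aryl ether at atmospheric pressure in a neutral solvent should be much faster than reduction of the aryl ketone, the pyranone or the tertiary benzylic alcohol, and the reaction is stopped once the ether is consumed.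

**Compound list**
1 | 2-bromo-6-hydroxybenzaldehyde | O=Cc1c(O)cccc1Br | starting material
2 | 2-(benzyloxy)-6-bromobenzaldehyde | O=Cc1c(OCc2ccccc2)cccc1Br | intermediate
3 | 2-[2-(benzyloxy)-6-bromophenyl]-1,3-dioxolane | Brc1cccc(OCc2ccccc2)c1C1OCCO1 | intermediate
4 | tert-butyl bromoacetate | CC(C)(C)OC(=O)CBr | starting material
5 | (2-tert-butoxy-2-oxoethyl)zinc bromide | CC(C)(C)OC(=O)C[Zn]Br | intermediate (not isolated)
6 | tert-butyl 2-[3-(benzyloxy)-2-(1,3-dioxolan-2-yl)phenyl]acetate | CC(C)(C)OC(=O)Cc1cccc(OCc2ccccc2)c1C1OCCO1 | intermediate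
7 | tert-butyl 2-[3-(benzyloxy)-2-formylphenyl]acetate | CC(C)(C)OC(=O)Cc1cccc(OCc2ccccc2)c1C=O | intermediate
8 | trimethyl[(1-phenylethenyl)oxy]silane | C=C(O[Si](C)(C)C)c1ccccc1 | starting material
9 | tert-butyl 2-{3-(benzyloxy)-2-[(1S)-1-hydroxy-3-oxo-3-phenylpropyl]phenyl}acetate | CC(C)(C)OC(=O)Cc1cccc(OCc2ccccc2)c1[C@@H](O)CC(=O)c1ccccc1 | intermediate
10 | (1S)-8-(benzyloxy)-1-(2-oxo-2-phenylethyl)isochroman-3-one | O=C1Cc2cccc(OCc3ccccc3)c2[C@H](CC(=O)c2ccccc2)O1 | intermediate
11 | (1S)-8-(benzyloxy)-1-[(Z)-2-phenyl-2-(triethylsilyloxy)ethenyl]-3-(triethylsilyloxy)-1H-isochromene | CC[Si](CC)(CC)OC1=Cc2cccc(OCc3ccccc3)c2[C@H](/C=C(\O[Si](CC)(CC)CC)c2ccccc2)O1 | intermediate (not isolated)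
12 | triethylsilyl (1S,2S)-5-(benzyloxy)-2-phenyl-2-(triethylsilyloxy)-1,2-dihydronaphthalene-1-carboxylate | C1=C[C@@](O[Si](CC)(CC)CC)(c2ccccc2)[C@@H](C(=O)O[Si](CC)(CC)CC)c2cccc(OCc3ccccc3)c21 | intermediate (not isolated)
13 | (1S,2S)-5-(benzyloxy)-2-phenyl-2-(triethylsilyloxy)-1,2-dihydronaphthalene-1-carboxylic acid | C1=C[C@@](O[Si](CC)(CC)CC)(c2ccccc2)[C@@H](C(=O)O)c2cccc(OCc3ccccc3)c21 | intermediate
14 | [(1R,2S)-5-(benzyloxy)-2-phenyl-2-(triethylsilyloxy)-1,2-dihydronaphthalen-1-yl]methanol | C1=C[C@@](O[Si](CC)(CC)CC)(c2ccccc2)[C@@H](CO)c2cccc(OCc3ccccc3)c21 | intermediate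
15 | (3S,4R)-8-(benzyloxy)-4-(hydroxymethyl)-3-phenyl-3-(triethylsilyloxy)-1,2,3,4-tetrahydronaphthalen-1-ol (both C1 epimers) | OC1C[C@@](O[Si](CC)(CC)CC)(c2ccccc2)[C@@H](CO)c2cccc(OCc3ccccc3)c21 | intermediate
16 | (1S,2S)-5-(benzyloxy)-4-oxo-2-phenyl-2-(triethylsilyloxy)-1,2,3,4-tetrahydronaphthalene-1-carbaldehyde | O=C1C[C@@](O[Si](CC)(CC)CC)(c2ccccc2)[C@@H](C=O)c2cccc(OCc3ccccc3)c21 | intermediate
17 | 2,2,6-trimethyl-4H-1,3-dioxin-4-one | CC1=CC(=O)OC(C)(C)O1 | starting material
18 | [(2,2-dimethyl-6-methylidene-6H-1,3-dioxin-4-yl)oxy]trimethylsilane | C=C1C=C(O[Si](C)(C)C)OC(C)(C)O1 | intermediate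
19 | 6-{2-[(1R,2S)-5-(benzyloxy)-4-oxo-2-phenyl-2-(triethylsilyloxy)-1,2,3,4-tetrahydronaphthalen-1-yl]-2-hydroxyethyl}-2,2-dimethyl-4H-1,3-dioxin-4-one (both carbinol epimers) | O=C1C[C@@](O[Si](CC)(CC)CC)(c2ccccc2)[C@@H](C(O)CC2=CC(=O)OC(C)(C)O2)c2cccc(OCc3ccccc3)c21 | intermediate
20 | 6-{2-[(1S,2S)-5-(benzyloxy)-4-oxo-2-phenyl-2-(triethylsilyloxy)-1,2,3,4-tetrahydronaphthalen-1-yl]-2-oxoethyl}-2,2-dimethyl-4H-1,3-dioxin-4-one | O=C1C[C@@](O[Si](CC)(CC)CC)(c2ccccc2)[C@@H](C(=O)CC2=CC(=O)OC(C)(C)O2)c2cccc(OCc3ccccc3)c21 | intermediate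
21 | 5-[(1S,2S)-5-(benzyloxy)-4-oxo-2-phenyl-2-(triethylsilyloxy)-1,2,3,4-tetrahydronaphthalen-1-yl]pent-1-ene-1,3,5-trione (acylketene) | O=C1C[C@@](O[Si](CC)(CC)CC)(c2ccccc2)[C@@H](C(=O)CC(=O)C=C=O)c2cccc(OCc3ccccc3)c21 | intermediate (not isolated)
22 | (3S,4R)-8-(benzyloxy)-4-(4-hydroxy-2-oxo-2H-pyran-6-yl)-3-phenyl-3-(triethylsilyloxy)-3,4-dihydronaphthalen-1(2H)-one | O=C1C[C@@](O[Si](CC)(CC)CC)(c2ccccc2)[C@@H](c2cc(O)cc(=O)o2)c2cccc(OCc3ccccc3)c21 | intermediate
23 | (3S,4S)-8-(benzyloxy)-3-hydroxy-4-(4-hydroxy-2-oxo-2H-pyran-6-yl)-3-phenyl-3,4-dihydronaphthalen-1(2H)-one | O=C1C[C@@](O)(c2ccccc2)[C@@H](c2cc(O)cc(=O)o2)c2cccc(OCc3ccccc3)c21 | intermediate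
24 | (3S,4S)-3,8-dihydroxy-4-(4-hydroxy-2-oxo-2H-pyran-6-yl)-3-phenyl-3,4-dihydronaphthalen-1(2H)-one | O=C1C[C@@](O)(c2ccccc2)[C@@H](c2cc(O)cc(=O)o2)c2cccc(O)c21 | target

**Step count**
Total: 16 steps. Longest linear sequence: 15 steps (steps 1–10 and 12–16); step 11 prepares the silyl dienol ether.

**Steps most likely to fail**

1. Step 7. The silyl triflate may assist ionisation of the benzylic, allylic C1–O bond (β-elimination that opens the lactone) before the lactone is silylated, or the lactone may enolise incompletely. The fallback sets out from 10 and gives up the one-flask electrophilic double silylation for a two-stage sequence without Lewis acid at the enolisation stage. The ketone alone is silylated (TESOTf, 1.1 equiv, Et3N, CH2Cl2, −78 °C) and the product is isolated as (1S)-8-(benzyloxy)-1-[(Z)-2-phenyl-2-(triethylsilyloxy)ethenyl]isochroman-3-one F1. The lactone is then deprotonated with KN(SiMe3)2 in the presence of TESCl (THF, −78 °C), and the ketene acetal 11 formed in this way should rearrange on warming to 12. Citric acid work-up returns to the route at 13.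

2. Step 5. Facial selectivity may be poor at the crowded 2,6-disubstituted aldehyde, and the aldol may lose water or revert. The fallback sets out from 7 and builds the carbinol by alkynylation instead of aldol addition. Phenylacetylene is added with Et2Zn, Ti(Oi-Pr)4 and BINOL (antipode chosen for Si-face delivery) to give tert-butyl 2-{3-(benzyloxy)-2-[(1S)-1-hydroxy-3-phenylprop-2-yn-1-yl]phenyl}acetate F2. TFA in CH2Cl2 closes the lactone to (1S)-8-(benzyloxy)-1-(phenylethynyl)isochroman-3-one F3. Gold-catalysed hydration ((Ph3P)AuNTf2, H2O, 1,4-dioxane, 60 °C) should place the carbonyl on the phenyl-bearing alkyne carbon, away from the electron-withdrawing acyloxy carbon; the lactone carbonyl cannot reach the alkyne, so no acyloxy shift is expected. The route is rejoined at 10.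

3. Step 12. The C4–H of aldehyde 16 is activated by the formyl group, the arene and the ortho acyl group, so enolisation may epimerise C4, and addition to the neopentyl-like carbonyl may be slow. The fallback sets out from 14 and attaches the chain before the C1 ketone exists. Dess–Martin oxidation gives (1S,2S)-5-(benzyloxy)-2-phenyl-2-(triethylsilyloxy)-1,2-dihydronaphthalene-1-carbaldehyde F4. Vinylogous Mukaiyama aldol addition of 18 (BF3·OEt2, CH2Cl2, −78 °C) gives 6-{2-[(1R,2S)-5-(benzyloxy)-2-phenyl-2-(triethylsilyloxy)-1,2-dihydronaphthalen-1-yl]-2-hydroxyethyl}-2,2-dimethyl-4H-1,3-dioxin-4-one F5. Mukaiyama hydration of the styrenic alkene (Co(acac)2, PhSiH3, O2) gives 6-{2-[(1R,2S)-5-(benzyloxy)-4-hydroxy-2-phenyl-2-(triethylsilyloxy)-1,2,3,4-tetrahydronaphthalen-1-yl]-2-hydroxyethyl}-2,2-dimethyl-4H-1,3-dioxin-4-one F6. Dess–Martin oxidation of both secondary alcohols rejoins the route at 20.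

Further compounds
F1 | step 7 | (1S)-8-(benzyloxy)-1-[(Z)-2-phenyl-2-(triethylsilyloxy)ethenyl]isochroman-3-one | O=C1Cc2cccc(OCc3ccccc3)c2[C@H](/C=C(\O[Si](CC)(CC)CC)c2ccccc2)O1
F2 | step 5 | tert-butyl 2-{3-(benzyloxy)-2-[(1S)-1-hydroxy-3-phenylprop-2-yn-1-yl]phenyl}acetate | CC(C)(C)OC(=O)Cc1cccc(OCc2ccccc2)c1[C@@H](O)C#Cc1ccccc1
F3 | step 5 | (1S)-8-(benzyloxy)-1-(phenylethynyl)isochroman-3-one | O=C1Cc2cccc(OCc3ccccc3)c2[C@H](C#Cc2ccccc2)O1
F4 | step 12 | (1S,2S)-5-(benzyloxy)-2-phenyl-2-(triethylsilyloxy)-1,2-dihydronaphthalene-1-carbaldehyde | C1=C[C@@](O[Si](CC)(CC)CC)(c2ccccc2)[C@@H](C=O)c2cccc(OCc3ccccc3)c21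
F5 | step 12 | 6-{2-[(1R,2S)-5-(benzyloxy)-2-phenyl-2-(triethylsilyloxy)-1,2-dihydronaphthalen-1-yl]-2-hydroxyethyl}-2,2-dimethyl-4H-1,3-dioxin-4-one | C1=C[C@@](O[Si](CC)(CC)CC)(c2ccccc2)[C@@H](C(O)CC2=CC(=O)OC(C)(C)O2)c2cccc(OCc3ccccc3)c21
F6 | step 12 | 6-{2-[(1R,2S)-5-(benzyloxy)-4-hydroxy-2-phenyl-2-(triethylsilyloxy)-1,2,3,4-tetrahydronaphthalen-1-yl]-2-hydroxyethyl}-2,2-dimethyl-4H-1,3-dioxin-4-one | OC1C[C@@](O[Si](CC)(CC)CC)(c2ccccc2)[C@@H](C(O)CC2=CC(=O)OC(C)(C)O2)c2cccc(OCc3ccccc3)c21
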